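## Retrosynthetic overview

1. The last ring closed is the saturated decalin ring [CH(fusion)–CH2–CH(OH)–CH(CH3)–CH(OH)–CH(fusion)]. It forms together with the adjoining cyclohexene and the 11-membered carbocycle by a transannular Diels–Alder reaction of a 19-membered (E,E,E)-trienone, which is itself made in the same flask by a Stille ring closure that only then creates the diene.
2. Enabling feature: this cyclohexane is fused to a cyclohexene whose C=C lies opposite the fusion bond, and the quaternary C(CH3) next to one fusion CH carries the tetronate acyl C=O (Diels–Alder retron: dienophile = quaternary C/fusion CH, diene termini = the other fusion CH and the allylic CH bearing the butenylene CH2). The quaternary C and that allylic CH are already bridged by the nine-atom chain through the spirotetronate, so the cycloaddition is transannular, and the four-carbon diol tether folds as a chair.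
3. Seco-precursor: C-3 lithiation of an O-methyl spirotetronate carrying a (2Z,5E)-6-iodohexadienyl chain, addition to an (E)-2-methyl-enal carrying the anti,anti-stereotriad and an (E)-alkenylstannane, then oxidation.
4. Spirotetronate: exo- and face-selective Diels–Alder reaction of a (E,E)-diene with (R)-2-tert-butyl-5-methylidene-1,3-dioxolan-4-one, methanolysis, Bestmann-ylide domino. Stereotriad: Brown crotylboration, iodocarbonate cyclisation, epoxide opening, cross-metathesis.
5. Ring order: spiro-cyclohexene (step 8), butenolide (step 10), transient 19-membered carbocycle, then cyclohexene + cyclohexane + 11-membered ring (all step 26); only desilylation and O-demethylation follow.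

Key step: step 26

Remark on the chemistry (assumption): the target is a 3-acyltetronic acid drawn as one enol tautomer; the final step delivers this tautomeric system. Its stereodescriptors are read from the SMILES (spiro-cyclohexene: C–Et R, spiro C S, C–CH3 R).

## Route

Step 1
Reactants: 1 (E)-2-methylpent-2-enal; 2 ethyl 2-(triphenyl-λ5-phosphanylidene)propanoate
Product: 3 ethyl (2E,4E)-2,4-dimethylhepta-2,4-dienoate
Conditions: PhMe, 90 °C
Reagents that add atoms: none
Why: Wittig olefination with a stabilised α-methyl ylide should give the (E)-trisubstituted enoate (ester trans to the alkenyl chain, methyl cis), while the (E)-geometry of the enal is untouched.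

Step 2
Reactants: 3 dienoate
Product: 4 (2E,4E)-2,4-dimethylhepta-2,4-dien-1-ol
Conditions: DIBAL-H (2.2 equiv), CH2Cl2, −78 °C; Rochelle-salt work-up
Reagents that add atoms: none
Why: DIBAL-H 1,2-reduction of a conjugated ester to the allylic alcohol leaves the diene untouched.

Step 3
Reactants: 4 dienol
Product: 5 (2E,4E)-1-bromo-2,4-dimethylhepta-2,4-diene
Conditions: CBr4, PPh3, CH2Cl2, 0 °C; used crude
Reagents that add atoms: carbon tetrabromide, BrC(Br)(Br)Br
Why: Appel bromination of a primary allylic alcohol proceeds by SN2 at the primary carbon under neutral conditions, so both alkene geometries are kept.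

Step 4
Reactants: 5 dienyl bromide; 6 (but-3-yn-1-yloxy)(tert-butyl)dimethylsilane
Product: 7 tert-butyl{[(6E,8E)-6,8-dimethylundeca-6,8-dien-3-yn-1-yl]oxy}dimethylsilane
Conditions: CuI (10 mol%), NaI (cat.), K2CO3, DMF, rt
Reagents that add atoms: none
Why: Copper(I)-catalysed coupling of a terminal alkyne with a primary allylic bromide (copper acetylide, attack at the unhindered α-carbon) should give the skipped enyne with the conjugated diene intact.

Step 5
Reactants: 8 (R)-lactic acid; 9 pivalaldehyde
Product: 10 (2R,5R)-2-tert-butyl-5-methyl-1,3-dioxolan-4-one (cis)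
Conditions: TsOH·H2O (cat.), H2SO4 (cat.), pentane, reflux (Dean–Stark); crystallisation from pentane, −78 °C
Reagents that add atoms: none
Why: Acid-catalysed acetalisation of an α-hydroxy acid gives mainly the cis-2,5-disubstituted dioxolanone, obtained pure by crystallisation; C-5 comes from (R)-lactic acid and the acetal carbon is set under thermodynamic control.

Step 6
Reactants: 10 dioxolanone
Product: 11 (2S,5S)-5-bromo-2-tert-butyl-5-methyl-1,3-dioxolan-4-one (Br trans to tert-butyl; acetal carbon spatially unchanged)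
Conditions: NBS, AIBN (cat.), CCl4, reflux
Reagents that add atoms: N-bromosuccinimide, O=C1CCC(=O)N1Br
Why: Wohl–Ziegler-type radical bromination at the captodatively stabilised C-5 position, with bromine entering anti to tert-butyl (this centre is removed in step 7).

Step 7
Reactants: 11 bromide
Product: 12 (2R)-2-tert-butyl-5-methylidene-1,3-dioxolan-4-one
Conditions: Et3N, CH2Cl2, 0 °C → rt
Reagents that add atoms: none
Why: Base-induced dehydrobromination gives the exocyclic alkene and leaves the acetal stereocentre untouched.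

Step 8
Reactants: 7 diene; 12 chiral dienophile
Product: 13 (2R,5S,6R,9R)-spiro-dioxolanone cycloadduct
Conditions: PhMe (2 M), BHT (cat.), 110 °C, sealed tube
Reagents that add atoms: none
Why: Thermal Diels–Alder reaction of a captodative 1,1-disubstituted dienophile: the CH2 terminus bonds to the ethyl-bearing diene carbon (largest HOMO coefficient, "para" to the inner methyl), the lactone C=O sits exo as is characteristic of this dioxolanone, and the diene adds anti to tert-butyl, so that the spiro carbon (S), the neighbouring quaternary carbon (R; methyl "inside", propargylic chain "outside" on the diene) and the ethyl-bearing carbon (R) are set together.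

Step 9
Reactants: 13 cycloadduct
Product: 14 methyl (1S,2R,5R)-1-hydroxy-cyclohexene-carboxylate
Conditions: NaOMe (cat.), MeOH, 0 °C → rt
Reagents that add atoms: methanol, CO
Why: Base-catalysed methanolysis of the dioxolanone (transesterification, then loss of pivalaldehyde from the hemiacetal alkoxide) frees the tertiary α-hydroxy methyl ester without touching a stereocentre.

Step 10
Reactants: 14 hydroxy ester; 15 (triphenyl-λ5-phosphanylidene)ethenone
Product: 17 (5S,6R,9R)-4-methoxy-spirotetronate with the silyloxypentynyl chain, via ester ylide 16 (not isolated)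
Conditions: PhMe, 110 °C
Reagents that add atoms: none
Why: Domino addition–intramolecular Wittig olefination (Bestmann-ylide tetronate synthesis): the tertiary OH adds to the ketene C=O and the resulting ester ylide olefinates the neighbouring methyl ester carbonyl, so the ester OCH3 becomes the 4-methoxy group of the butenolide and the spiro centre is untouched.

Step 11
Reactants: 17 alkyne
Product: 18 (Z)-alkenyl silyl ether
Conditions: H2 (1 atm), Lindlar catalyst, quinoline, EtOAc, rt
Reagents that add atoms: none
Why: Lindlar semi-hydrogenation (syn addition on poisoned Pd) should give the (Z)-alkene; the hindered trisubstituted ring alkene and the butenolide are not reduced.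

Step 12
Reactants: 18 silyl ether
Product: 19 (Z)-homoallylic alcohol
Conditions: HF·pyridine, pyridine, THF, 0 °C → rt
Reagents that add atoms: none
Why: Fluoride cleavage of a primary TBS ether; the methyl tetronate (vinylogous carbonate) is stable to these conditions.

Step 13
Reactants: 19 alcohol
Product: 20 (3Z)-β,γ-unsaturated aldehyde
Conditions: Dess–Martin periodinane, NaHCO3, CH2Cl2, 0 °C; used at once
Reagents that add atoms: none
Why: Buffered Dess–Martin oxidation gives the skipped aldehyde without acid- or base-induced migration of the (Z)-alkene.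

Step 14
Reactants: 20 aldehyde
Product: 21 (5S,6R,9R)-6-[(2Z,5E)-6-iodohexa-2,5-dien-1-yl] spirotetronate
Conditions: CrCl2 (6 equiv), CHI3 (2 equiv), THF–dioxane, 0 °C → rt
Reagents that add atoms: iodoform, IC(I)I
Why: Takai olefination (gem-dichromium species from CHI3/CrCl2) converts the aldehyde into the alkenyl iodide, the (E)-isomer being favoured by anti elimination from the β-oxido-chromium intermediate.

Step 15
Reactants: 22 3-(trimethylsilyl)prop-2-ynal
Product: 23 (3S,4S)-4-methyl-1-(trimethylsilyl)hex-5-en-1-yn-3-ol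
Conditions: (E)-crotyl-B(Ipc)2 [freshly made at −78 °C from (−)-Ipc2BOMe, (E)-but-2-ene, n-BuLi, KOt-Bu, BF3·OEt2], THF, −78 °C; then NaOH, H2O2
Reagents that add atoms: (E)-crotyldiisopinocampheylborane (Ipc from (+)-α-pinene), C/C=C/CB([C@@H]1C[C@@H]2C[C@@H](C2(C)C)[C@H]1C)[C@@H]1C[C@@H]2C[C@@H](C2(C)C)[C@H]1C
Why: Brown asymmetric crotylboration through a chair Zimmerman–Traxler transition state: the (E)-crotyl geometry gives the 3,4-anti relation and the isopinocampheyl groups select the aldehyde face that leads to (3S,4S).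

Step 16
Reactants: 23 homoallylic alcohol
Product: 24 tert-butyl (3S,4S)-4-methyl-1-(trimethylsilyl)hex-5-en-1-yn-3-yl carbonate
Conditions: Boc2O, DMAP (cat.), MeCN, rt
Reagents that add atoms: di-tert-butyl dicarbonate, CC(C)(C)OC(=O)OC(=O)OC(C)(C)C
Why: DMAP-catalysed acylation of the secondary alcohol installs the carbonate needed as internal oxygen nucleophile.

Step 17
Reactants: 24 carbonate
Product: 25 (4R,5R,6S)-4-(iodomethyl)-5-methyl-6-[(trimethylsilyl)ethynyl]-1,3-dioxan-2-one
Conditions: IBr, PhMe, −85 °C
Reagents that add atoms: iodine monobromide, IBr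
Why: Iodocarbonate cyclisation (iodonium formation, 6-exo attack of the carbonate C=O, loss of tert-butyl as the bromide) through a chair with alkynyl, methyl and CH2I all equatorial, which sets the new C–O centre 1,3-syn to the existing carbinol and anti to the methyl group.

Step 18
Reactants: 25 iodocarbonate
Product: 27 (3S,4R)-4-[(2R)-oxiran-2-yl]pent-1-yn-3-ol, via iodo diol 26 (not isolated)
Conditions: K2CO3, MeOH, rt
Reagents that add atoms: none
Why: Carbonate methanolysis followed by intramolecular Williamson closure of the iodohydrin gives the epoxide with retention at the carbinol carbon, and the alkynylsilane is cleaved in the same pot.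

Step 19
Reactants: 27 epoxy alcohol
Product: 28 tert-butyldimethylsilyl ether of 27
Conditions: TBSCl, imidazole, DMF, rt
Reagents that add atoms: tert-butyldimethylsilyl chloride, CC(C)(C)[Si](C)(C)Cl
Why: Silylation under non-Lewis-acidic conditions protects the propargylic alcohol and leaves the epoxide intact.

Step 20
Reactants: 28 epoxide
Product: 29 (4S,5S,6S)-6-[(tert-butyldimethylsilyl)oxy]-5-methyloct-1-en-7-yn-4-ol
Conditions: CH2=CHMgBr (3 equiv), CuI (10 mol%), THF, −40 → −20 °C
Reagents that add atoms: vinylmagnesium bromide, C=C[Mg]Br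
Why: Copper-catalysed Grignard opening of a terminal epoxide occurs by SN2 at the CH2 carbon, so the carbinol stereocentre is untouched (the extra Grignard covers the acidic alkyne C–H).

Step 21
Reactants: 29 alcohol
Product: 30 (4S,5S,6S)-4,6-bis[(tert-butyldimethylsilyl)oxy]-5-methyloct-1-en-7-yne
Conditions: TBSOTf, 2,6-lutidine, CH2Cl2, −78 → 0 °C
Reagents that add atoms: tert-butyldimethylsilyl triflate, CC(C)(C)[Si](C)(C)OS(=O)(=O)C(F)(F)F
Why: Silylation of the hindered secondary alcohol with the silyl triflate gives the two separately protected hydroxyls, which can both sit equatorial in the later chair-like tether.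

Step 22
Reactants: 30 enyne
Product: 31 tributyl{(1E,3S,4S,5S)-3,5-bis[(tert-butyldimethylsilyl)oxy]-4-methylocta-1,7-dien-1-yl}stannane
Conditions: Bu3SnH, PdCl2(PPh3)2 (2 mol%), THF, 0 °C
Reagents that add atoms: tributyltin hydride, CCCC[SnH](CCCC)CCCC
Why: Palladium-catalysed syn-hydrostannation of the terminal alkyne places tin on the terminal carbon, away from the branched propargylic centre, giving the (E)-alkenylstannane; the isolated alkene is inert.

Step 23
Reactants: 31 dienylstannane; 32 methacrolein
Product: 33 (2E,5S,6S,7S,8E)-5,7-bis[(tert-butyldimethylsilyl)oxy]-2,6-dimethyl-9-(tributylstannyl)nona-2,8-dienal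
Conditions: Hoveyda–Grubbs II catalyst (5 mol%), methacrolein (10 equiv), CH2Cl2, 40 °C
Reagents that add atoms: none
Why: Olefin cross-metathesis of the terminal alkene with methacrolein should give the (E)-2-methyl-enal (thermodynamic geometry), the hindered 1,2-disubstituted alkenylstannane being a spectator.

Step 24
Reactants: 21 spirotetronate iodide; 33 enal
Product: 35 C-3 (1-hydroxyalkenyl) spirotetronate (both carbinol epimers), via C-3 lithiated tetronate 34 (not isolated)
Conditions: LDA (1.1 equiv), THF, −78 °C; then 33, −78 °C; H2O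
Reagents that add atoms: none
Why: Deprotonation of the 4-methoxybutenolide at C-3 (the only acidic site, as the spiro C-5 bears no hydrogen) and 1,2-addition of the alkenyllithium to the enal; both carbinol epimers are carried on because the centre is oxidised next.

Step 25
Reactants: 35 carbinol
Product: 36 3-[(2E)-2-methylenoyl] spirotetronate (seco-precursor)
Conditions: Dess–Martin periodinane, NaHCO3, CH2Cl2, 0 °C → rt
Reagents that add atoms: none
Why: Dess–Martin oxidation of the doubly allylic alcohol converges the epimers to the cross-conjugated ketone and thereby activates the (E)-2-methyl alkene as dienophile; the buffered conditions spare the alkenylstannane.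

Step 26
Reactants: 36 seco-precursor
Product: 38 bis-TBS ether of the O-methyl tetronate of the target (pentacycle), via macrocyclic trienone 37 (not isolated)
Conditions: Pd2(dba)3 (15 mol%), AsPh3 (60 mol%), degassed DMF (1 mM, syringe-pump addition), rt; then 80 °C, BHT
Reagents that add atoms: none
Why: Oxidative addition of Pd(0) into the (E)-alkenyl iodide, Sn→Pd transmetallation of the (E)-alkenylstannane and reductive elimination close the 19-membered ring at the alkenyl–alkenyl bond and only thereby create the (E,E)-diene, which then adds across the (E)-2-methyl-enone in a concerted suprafacial transannular [4+2] cycloaddition (closest known type: cross-coupling macrocyclisation followed by transannular Diels–Alder reaction of a macrocyclic (E,E,E)-trienone). The cyclohexene closes through both new σ-bonds, the saturated six-membered ring through the fusion bond (enone β-carbon to the proximal diene terminus) across the four-carbon tether in a chair-like array, and the 11-membered ring remains as the residue of the macrocycle once the enone α-carbon is bonded to the distal diene terminus. The four new stereocentres are related to each other by the alkene geometries (E,E-diene: the two terminus substituents cis; E-enone: acyl and tether CH2 trans) and by the endo position of the ketone under the diene, which gives the trans ring fusion and the cis-fused macrocycle, whereas the exo mode would need a trans-bridged 11-membered ring. Their sense relative to the existing centres (diene face) is set by the tether, whose chair carries both OTBS groups equatorial and the methyl axial in the productive transition state but would need both OTBS groups 1,3-diaxial in the other, supported by the rigid spirotetronate bridge. Regiochemistry is fixed by the two tethers, and a premature cycloaddition is excluded because no diene exists before the ring closure.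

Step 27
Reactants: 38 bis-silyl ether
Product: 39 O-methyl tetronate diol
Conditions: HF·pyridine, pyridine, THF, 0 °C → rt
Reagents that add atoms: none
Why: Fluoride cleavage of the two secondary TBS ethers, to which the alkenes and the methyl tetronate are inert.

Step 28
Reactants: 39 O-methyl tetronate
Product: 40 target CNP0259772.1
Conditions: LiCl (10 equiv), DMSO, 50 °C; aq. HCl work-up
Reagents that add atoms: none
Why: SN2 demethylation of the vinylogous methyl ester by chloride gives the lithium 3-acyltetronate, which is protonated on acidic work-up to the 3-acyltetronic acid (drawn enol tautomer).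

## Compound list

1 | (E)-2-methylpent-2-enal | CC/C=C(\C)C=O | starting material
2 | ethyl 2-(triphenyl-λ5-phosphanylidene)propanoate | CCOC(=O)C(C)=P(c1ccccc1)(c1ccccc1)c1ccccc1 | starting material
3 | ethyl (2E,4E)-2,4-dimethylhepta-2,4-dienoate | CCOC(=O)/C(C)=C/C(C)=C/CC | intermediate
4 | (2E,4E)-2,4-dimethylhepta-2,4-dien-1-ol | OC/C(C)=C/C(C)=C/CC | intermediate
5 | (2E,4E)-1-bromo-2,4-dimethylhepta-2,4-diene | BrC/C(C)=C/C(C)=C/CC | intermediate
6 | (but-3-yn-1-yloxy)(tert-butyl)dimethylsilane | C#CCCO[Si](C)(C)C(C)(C)C | starting material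
7 | tert-butyl{[(6E,8E)-6,8-dimethylundeca-6,8-dien-3-yn-1-yl]oxy}dimethylsilane | CC/C=C(C)/C=C(\C)CC#CCCO[Si](C)(C)C(C)(C)C | intermediate
8 | (R)-lactic acid | C[C@@H](O)C(=O)O | starting material
9 | pivalaldehyde | CC(C)(C)C=O | starting material
10 | (2R,5R)-2-tert-butyl-5-methyl-1,3-dioxolan-4-one (cis) | C[C@H]1O[C@@H](C(C)(C)C)OC1=O | intermediate
11 | (2S,5S)-5-bromo-2-tert-butyl-5-methyl-1,3-dioxolan-4-one (Br trans to tert-butyl) | C[C@@]1(Br)O[C@@H](C(C)(C)C)OC1=O | intermediate
12 | (2R)-2-tert-butyl-5-methylidene-1,3-dioxolan-4-one | C=C1O[C@@H](C(C)(C)C)OC1=O | intermediate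
13 | (2R,5S,6R,9R)-2-tert-butyl-6-{5-[(tert-butyldimethylsilyl)oxy]pent-2-yn-1-yl}-9-ethyl-6,8-dimethyl-1,3-dioxaspiro[4.5]dec-7-en-4-one | CC[C@@H]1C[C@]2(O[C@@H](C(C)(C)C)OC2=O)[C@](C)(CC#CCCO[Si](C)(C)C(C)(C)C)C=C1C | intermediate
14 | methyl (1S,2R,5R)-2-{5-[(tert-butyldimethylsilyl)oxy]pent-2-yn-1-yl}-5-ethyl-1-hydroxy-2,4-dimethylcyclohex-3-ene-1-carboxylate | CC[C@@H]1C[C@@](O)(C(=O)OC)[C@](C)(CC#CCCO[Si](C)(C)C(C)(C)C)C=C1C | intermediate
15 | (triphenyl-λ5-phosphanylidene)ethenone (Bestmann ylide) | O=C=C=P(c1ccccc1)(c1ccccc1)c1ccccc1 | starting material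
16 | O-[(triphenyl-λ5-phosphanylidene)acetyl] derivative of 14 (ester ylide; configuration as in 14) | CC[C@@H]1C[C@@](OC(=O)C=P(c2ccccc2)(c2ccccc2)c2ccccc2)(C(=O)OC)[C@](C)(CC#CCCO[Si](C)(C)C(C)(C)C)C=C1C | intermediate (not isolated)
17 | (5S,6R,9R)-6-{5-[(tert-butyldimethylsilyl)oxy]pent-2-yn-1-yl}-9-ethyl-4-methoxy-6,8-dimethyl-1-oxaspiro[4.5]deca-3,7-dien-2-one | CC[C@@H]1C[C@]2(OC(=O)C=C2OC)[C@](C)(CC#CCCO[Si](C)(C)C(C)(C)C)C=C1C | intermediate
18 | (5S,6R,9R)-6-{(2Z)-5-[(tert-butyldimethylsilyl)oxy]pent-2-en-1-yl}-9-ethyl-4-methoxy-6,8-dimethyl-1-oxaspiro[4.5]deca-3,7-dien-2-one | CC[C@@H]1C[C@]2(OC(=O)C=C2OC)[C@](C)(C/C=C\CCO[Si](C)(C)C(C)(C)C)C=C1C | intermediate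
19 | (5S,6R,9R)-9-ethyl-6-[(2Z)-5-hydroxypent-2-en-1-yl]-4-methoxy-6,8-dimethyl-1-oxaspiro[4.5]deca-3,7-dien-2-one | CC[C@@H]1C[C@]2(OC(=O)C=C2OC)[C@](C)(C/C=C\CCO)C=C1C | intermediate
20 | (3Z)-5-[(5S,6R,9R)-9-ethyl-4-methoxy-6,8-dimethyl-2-oxo-1-oxaspiro[4.5]deca-3,7-dien-6-yl]pent-3-enal | CC[C@@H]1C[C@]2(OC(=O)C=C2OC)[C@](C)(C/C=C\CC=O)C=C1C | intermediate
21 | (5S,6R,9R)-9-ethyl-6-[(2Z,5E)-6-iodohexa-2,5-dien-1-yl]-4-methoxy-6,8-dimethyl-1-oxaspiro[4.5]deca-3,7-dien-2-one | CC[C@@H]1C[C@]2(OC(=O)C=C2OC)[C@](C)(C/C=C\C/C=C/I)C=C1C | intermediate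
22 | 3-(trimethylsilyl)prop-2-ynal | C[Si](C)(C)C#CC=O | starting material
23 | (3S,4S)-4-methyl-1-(trimethylsilyl)hex-5-en-1-yn-3-ol (anti) | C=C[C@H](C)[C@H](O)C#C[Si](C)(C)C | intermediate
24 | tert-butyl (3S,4S)-4-methyl-1-(trimethylsilyl)hex-5-en-1-yn-3-yl carbonate | C=C[C@H](C)[C@H](OC(=O)OC(C)(C)C)C#C[Si](C)(C)C | intermediate
25 | (4R,5R,6S)-4-(iodomethyl)-5-methyl-6-[(trimethylsilyl)ethynyl]-1,3-dioxan-2-one (all substituents equatorial) | IC[C@@H]1OC(=O)O[C@H](C#C[Si](C)(C)C)[C@H]1C | intermediate
26 | (3S,4R,5R)-6-iodo-4-methylhex-1-yne-3,5-diol | C#C[C@@H](O)[C@@H](C)[C@@H](O)CI | intermediate (not isolated)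
27 | (3S,4R)-4-[(2R)-oxiran-2-yl]pent-1-yn-3-ol | C#C[C@@H](O)[C@@H](C)[C@@H]1CO1 | intermediate
28 | tert-butyldimethyl{[(3S,4S)-4-[(2R)-oxiran-2-yl]pent-1-yn-3-yl]oxy}silane | C#C[C@@H](O[Si](C)(C)C(C)(C)C)[C@@H](C)[C@@H]1CO1 | intermediate
29 | (4S,5S,6S)-6-[(tert-butyldimethylsilyl)oxy]-5-methyloct-1-en-7-yn-4-ol | C#C[C@@H](O[Si](C)(C)C(C)(C)C)[C@@H](C)[C@@H](O)CC=C | intermediate
30 | (4S,5S,6S)-4,6-bis[(tert-butyldimethylsilyl)oxy]-5-methyloct-1-en-7-yne | C#C[C@@H](O[Si](C)(C)C(C)(C)C)[C@@H](C)[C@@H](O[Si](C)(C)C(C)(C)C)CC=C | intermediate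
31 | tributyl{(1E,3S,4S,5S)-3,5-bis[(tert-butyldimethylsilyl)oxy]-4-methylocta-1,7-dien-1-yl}stannane | CCCC[Sn](CCCC)(CCCC)/C=C/[C@@H](O[Si](C)(C)C(C)(C)C)[C@@H](C)[C@@H](O[Si](C)(C)C(C)(C)C)CC=C | intermediate
32 | methacrolein (2-methylprop-2-enal) | CC(=C)C=O | starting material
33 | (2E,5S,6S,7S,8E)-5,7-bis[(tert-butyldimethylsilyl)oxy]-2,6-dimethyl-9-(tributylstannyl)nona-2,8-dienal | CCCC[Sn](CCCC)(CCCC)/C=C/[C@@H](O[Si](C)(C)C(C)(C)C)[C@@H](C)[C@@H](O[Si](C)(C)C(C)(C)C)C/C=C(\C)C=O | intermediate
34 | 3-lithio derivative of 21 (C-3 lithiated 4-methoxybutenolide) | CC[C@@H]1C[C@]2(OC(=O)C([Li])=C2OC)[C@](C)(C/C=C\C/C=C/I)C=C1C | intermediate (not isolated)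
35 | (5S,6R,9R)-3-[(2E,5S,6S,7S,8E)-5,7-bis(tert-butyldimethylsilyloxy)-1-hydroxy-2,6-dimethyl-9-(tributylstannyl)nona-2,8-dien-1-yl]-9-ethyl-6-[(2Z,5E)-6-iodohexa-2,5-dien-1-yl]-4-methoxy-6,8-dimethyl-1-oxaspiro[4.5]deca-3,7-dien-2-one (both carbinol epimers) | CC[C@@H]1C[C@]2(OC(=O)C(C(O)/C(C)=C/C[C@H](O[Si](C)(C)C(C)(C)C)[C@H](C)[C@H](O[Si](C)(C)C(C)(C)C)/C=C/[Sn](CCCC)(CCCC)CCCC)=C2OC)[C@](C)(C/C=C\C/C=C/I)C=C1C | intermediate
36 | the corresponding 3-[(2E,5S,6S,7S,8E)-nona-2,8-dienoyl] ketone of 35 (seco-precursor) | CC[C@@H]1C[C@]2(OC(=O)C(C(=O)/C(C)=C/C[C@H](O[Si](C)(C)C(C)(C)C)[C@H](C)[C@H](O[Si](C)(C)C(C)(C)C)/C=C/[Sn](CCCC)(CCCC)CCCC)=C2OC)[C@](C)(C/C=C\C/C=C/I)C=C1C | intermediate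
37 | 19-membered macrocyclic trienone formed from 36 by C–C bonding of the iodo- and stannyl-bearing alkenyl carbons [(E)-enone, (E,E)-diene, (Z)-alkene; stereocentres as in 36] | CC[C@@H]1C[C@]23OC(=O)C(=C3OC)C(=O)/C(C)=C/C[C@H](O[Si](C)(C)C(C)(C)C)[C@H](C)[C@H](O[Si](C)(C)C(C)(C)C)/C=C/C=C/C/C=C\C[C@]2(C)C=C1C | intermediate (not isolated)
38 | bis(tert-butyldimethylsilyl) ether of the 4-O-methyl tetronate of the target (pentacycle; all centres as in the target) | CC[C@@H]1C[C@]23OC(=O)C(=C3OC)C(=O)[C@@]4(C)[C@@H]5C[C@H](O[Si](C)(C)C(C)(C)C)[C@H](C)[C@H](O[Si](C)(C)C(C)(C)C)[C@H]5C=C[C@H]4C/C=C\C[C@]2(C)C=C1C | intermediate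
39 | 4-O-methyl tetronate of the target (free diol) | CC[C@@H]1C[C@]23OC(=O)C(=C3OC)C(=O)[C@@]4(C)[C@@H]5C[C@H](O)[C@H](C)[C@H](O)[C@H]5C=C[C@H]4C/C=C\C[C@]2(C)C=C1C | intermediate
40 | CNP0259772.1 (3-acyl spirotetronic acid, trans-decalin diol) | CC[C@@H]1C[C@]23OC(=O)/C(=C(\O)[C@@]4(C)[C@@H]5C[C@H](O)[C@H](C)[C@H](O)[C@H]5C=C[C@H]4C/C=C\C[C@]2(C)C=C1C)C3=O | target

## Step count and risks

Total step count: 28. Longest linear sequence: 16 (steps 1–4, 8–14, 24–28).

Steps most likely to fail:

1. Step 26. The ring closure may lose out to intermolecular coupling or protodestannylation at the temperature it needs, and the cycloaddition, run in hot DMF, may proceed through the wrong diene face or not go to completion. The fallback sets out from 35 and returns at 38. Carbinol 35 is cyclised first at the alcohol oxidation level, where the alkene next to the carbinol is not a dienophile and the mixture can be heated: Stille macrocyclisation (Pd2(dba)3, AsPh3, DMF, 1 mM, 40–60 °C) should give the macrocyclic (E,E)-dienyl carbinol F1, which can be purified. Dess–Martin oxidation at 0 °C then generates trienone 37 free of palladium and tin, and the transannular Diels–Alder reaction is run on it in CH2Cl2 with Me2AlCl at −78 → −20 °C, where Lewis-acid activation of the ketone should sharpen endo and facial selectivity, to give 38.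

2. Step 8. The cycloaddition may be too slow (tetrasubstituted diene with an inside methyl, two adjacent fully substituted carbons formed), so that decomposition of the dienophile and erosion of exo selectivity compete. The fallback sets out from 7 and returns at 14. A low-temperature, catalyst-controlled Diels–Alder reaction of 7 with 2-(benzoyloxy)acrolein under chiral primary-ammonium (iminium) catalysis, the mode established for α-acyloxyacroleins with the formyl group exo, should give the α-benzoyloxy aldehyde F2. Pinnick oxidation gives the acid F3, TMSCHN2 the methyl ester F4, and benzoate methanolysis (NaOMe, MeOH) the hydroxy ester 14.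

3. Step 10. The hindered tertiary hydroxyl may add to the ketenylidene ylide only sluggishly, or the ester ylide 16 may stall before olefinating the congested ester carbonyl. The fallback sets out from 14 and returns at 17. Acetylation (Ac2O, Sc(OTf)3 cat., MeCN) should give the tertiary acetate F5, Dieckmann condensation (LiHMDS, THF, −78 → 0 °C) the spirotetronic acid F6, and O-methylation (Me2SO4, K2CO3, acetone) the methyl tetronate 17.

## Further compounds

F1 | step 26 | macrocyclic (E,E)-dienyl carbinol (19-membered ring; alcohol oxidation level of 37, both carbinol epimers) | CC[C@@H]1C[C@]23OC(=O)C(=C3OC)C(O)/C(C)=C/C[C@H](O[Si](C)(C)C(C)(C)C)[C@H](C)[C@H](O[Si](C)(C)C(C)(C)C)/C=C/C=C/C/C=C\C[C@]2(C)C=C1C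
F2 | step 8 | (1S,2R,5R)-2-{5-[(tert-butyldimethylsilyl)oxy]pent-2-yn-1-yl}-5-ethyl-1-formyl-2,4-dimethylcyclohex-3-en-1-yl benzoate | CC[C@@H]1C[C@@](OC(=O)c2ccccc2)(C=O)[C@](C)(CC#CCCO[Si](C)(C)C(C)(C)C)C=C1C
F3 | step 8 | (1S,2R,5R)-1-(benzoyloxy)-2-{5-[(tert-butyldimethylsilyl)oxy]pent-2-yn-1-yl}-5-ethyl-2,4-dimethylcyclohex-3-ene-1-carboxylic acid | CC[C@@H]1C[C@@](OC(=O)c2ccccc2)(C(=O)O)[C@](C)(CC#CCCO[Si](C)(C)C(C)(C)C)C=C1C
F4 | step 8 | methyl (1S,2R,5R)-1-(benzoyloxy)-2-{5-[(tert-butyldimethylsilyl)oxy]pent-2-yn-1-yl}-5-ethyl-2,4-dimethylcyclohex-3-ene-1-carboxylate | CC[C@@H]1C[C@@](OC(=O)c2ccccc2)(C(=O)OC)[C@](C)(CC#CCCO[Si](C)(C)C(C)(C)C)C=C1C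
F5 | step 10 | methyl (1S,2R,5R)-1-acetoxy-2-{5-[(tert-butyldimethylsilyl)oxy]pent-2-yn-1-yl}-5-ethyl-2,4-dimethylcyclohex-3-ene-1-carboxylate | CC[C@@H]1C[C@@](OC(C)=O)(C(=O)OC)[C@](C)(CC#CCCO[Si](C)(C)C(C)(C)C)C=C1C
F6 | step 10 | (5S,6R,9R)-6-{5-[(tert-butyldimethylsilyl)oxy]pent-2-yn-1-yl}-9-ethyl-4-hydroxy-6,8-dimethyl-1-oxaspiro[4.5]deca-3,7-dien-2-one | CC[C@@H]1C[C@]2(OC(=O)C=C2O)[C@](C)(CC#CCCO[Si](C)(C)C(C)(C)C)C=C1C
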